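The ten-membered carbocycle is closed last, at C7–C8 (germacrane numbering), by an intramolecular chromium-mediated carbonyl allylation. The step exploits the homoallylic alcohol array C13=C11–C7–C8–O8 that joins the lactone ring to the ring carbon C8: a 3-(bromomethyl)butenolide, in which the lactone ring and C6 already exist, becomes an allylchromium whose γ-carbon C7 attacks the C8 aldehyde. One operation forms the ring, the exocyclic methylene and the C7 and C8 stereocentres. The precursor is an open-chain butenolide dialdehyde with C6 as its only stereocentre; the C14 enal cannot compete for geometric reasons. A Mitsunobu esterification then inverts C8 while attaching the (S)-2-methylbutanoate.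

Key step: step 11

Assumption: germacrane numbering is used (ring C1–C10; lactone C12(=O)–O–C6 on C11–C7; C13 methylene on C11; C14 on C10; C15 on C4), and (R,R)-ProPhenol is taken as the ligand enantiomer that gives Re-face alkynylation in step 4; its antipode would be used if the sense is opposite.

Step 1
Reactants: 1 diethyl (2-oxooxolan-3-yl)phosphonate; 2 acrolein
Product: 3 (3E)-3-(prop-2-en-1-ylidene)oxolan-2-one
Conditions: LiCl, i-Pr2NEt, MeCN, 0 °C to rt
Reagents that add atoms: none
Why: Horner–Wadsworth–Emmons olefination under Masamune–Roush conditions should give mainly the (E)-alkylidene lactone (C2 trans to the C14 carbonyl), which already holds C8, C9, C10, C14 and the C1=C10 geometry of the target; the minor (Z)-isomer is removed by chromatography.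

Step 2
Reactants: 3 (3E)-3-(prop-2-en-1-ylidene)oxolan-2-one
Product: 4 (2E)-2-(2-hydroxyethyl)penta-2,4-dien-1-ol
Conditions: i-Bu2AlH (excess), CH2Cl2, −78 to 0 °C; aqueous potassium sodium tartrate (KNaC4H4O6)
Reagents that add atoms: none
Why: 1,2-reduction of the conjugated lactone by i-Bu2AlH should open it to the allylic (C14) and homoallylic (C8) primary alcohols without touching the diene or its geometry.

Step 3
Reactants: 4 (2E)-2-(2-hydroxyethyl)penta-2,4-dien-1-ol
Product: 5 triethyl{[(2E)-2-{2-[(triethylsilyl)oxy]ethyl}penta-2,4-dien-1-yl]oxy}silane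
Conditions: Et3SiCl, imidazole, CH2Cl2, 0 °C
Reagents that add atoms: chlorotriethylsilane, CC[Si](Cl)(CC)CC
Why: standard silylation masks both primary alcohols as triethylsilyl ethers, which can later be removed together by mild acid in the presence of the tert-butyldiphenylsilyl ether.

Step 4
Reactants: 6 (2E)-but-2-enal; 7 tert-butyldiphenyl(prop-2-yn-1-yloxy)silane
Product: 8 (4S,5E)-1-[(tert-butyldiphenylsilyl)oxy]hept-5-en-2-yn-4-ol
Conditions: (R,R)-ProPhenol (10 mol%), Me2Zn, Ph3PO, toluene, 0 °C
Reagents that add atoms: none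
Why: zinc–ProPhenol catalysed enantioselective alkynylation of an α,β-unsaturated aldehyde should set C6 as (S) by Re-face addition of the zinc alkynylide inside the dinuclear zinc pocket; the CH3CH= terminus is a traceless handle that leaves as propene in step 8.

Step 5
Reactants: 8 (4S,5E)-1-[(tert-butyldiphenylsilyl)oxy]hept-5-en-2-yn-4-ol
Product: 10 (2Z,4S,5E)-1-[(tert-butyldiphenylsilyl)oxy]-2-iodohepta-2,5-dien-4-ol, via vinylalanate 9 (not isolated)
Conditions: NaAlH2(OCH2CH2OMe)2, THF, 0 °C; then I2, −78 to 0 °C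
Reagents that add atoms: iodine, II; sodium bis(2-methoxyethoxy)aluminium dihydride, [Na+].COCCO[AlH2-]OCCOC (its aluminium and alkoxide ligands stay only in intermediate 9)
Why: hydroxyl-directed trans-hydroalumination of the propargylic alcohol places aluminium on the distal alkyne carbon C4 within a five-membered alkoxyaluminate, and iodinolysis with retention should give the iodoalkene with iodine cis to C6, which fixes the C4=C5 geometry.

Step 6
Reactants: 5 triethyl{[(2E)-2-{2-[(triethylsilyl)oxy]ethyl}penta-2,4-dien-1-yl]oxy}silane; 10 (2Z,4S,5E)-1-[(tert-butyldiphenylsilyl)oxy]-2-iodohepta-2,5-dien-4-ol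
Product: 12 (2E,4S,5E,9E)-6-{[(tert-butyldiphenylsilyl)oxy]methyl}-10-{[(triethylsilyl)oxy]methyl}-12-[(triethylsilyl)oxy]dodeca-2,5,9-trien-4-ol, via alkylborane 11 (not isolated)
Conditions: 9-BBN, THF, 0 °C to rt; then 10, Pd(dppf)Cl2 (10 mol%), AsPh3, Cs2CO3, DMF/THF/H2O, rt
Reagents that add atoms: 9-borabicyclo[3.3.1]nonane, B1C2CCCC1CCC2 (its boron stays only in intermediate 11)
Why: 9-BBN should add only to the terminal CH2= of the 4,4-disubstituted 1,3-diene to give the homoallylic borane, and B-alkyl Suzuki–Miyaura coupling replaces iodine with retention, so that C3 ends cis to C6 and C15 trans (the ring-cis C4=C5 olefin) with the free alcohol and silyl ethers tolerated.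

Step 7
Reactants: 12 (2E,4S,5E,9E)-6-{[(tert-butyldiphenylsilyl)oxy]methyl}-10-{[(triethylsilyl)oxy]methyl}-12-[(triethylsilyl)oxy]dodeca-2,5,9-trien-4-ol; 13 2-(bromomethyl)prop-2-enoic acid
Product: 14 (2E,4S,5E,9E)-6-{[(tert-butyldiphenylsilyl)oxy]methyl}-10-{[(triethylsilyl)oxy]methyl}-12-[(triethylsilyl)oxy]dodeca-2,5,9-trien-4-yl 2-(bromomethyl)prop-2-enoate
Conditions: DCC, DMAP (cat.), CH2Cl2, 0 °C
Reagents that add atoms: none
Why: Steglich esterification acylates the only free (secondary bis-allylic) alcohol with retention at C6, and catalytic DMAP at 0 °C spares the allylic bromide.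

Step 8
Reactants: 14 (2E,4S,5E,9E)-6-{[(tert-butyldiphenylsilyl)oxy]methyl}-10-{[(triethylsilyl)oxy]methyl}-12-[(triethylsilyl)oxy]dodeca-2,5,9-trien-4-yl 2-(bromomethyl)prop-2-enoate
Product: 15 (5R)-3-(bromomethyl)-5-[(1E,5E)-2-{[(tert-butyldiphenylsilyl)oxy]methyl}-6-{[(triethylsilyl)oxy]methyl}-8-[(triethylsilyl)oxy]octa-1,5-dien-1-yl]furan-2(5H)-one
Conditions: second-generation Hoveyda–Grubbs catalyst (10 mol%), toluene, 60 °C
Reagents that add atoms: none
Why: ring-closing metathesis between the acrylate methylene and the propenyl group (propene is lost) should close the five-membered lactone ring as a 3-(bromomethyl)butenolide, while the two trisubstituted olefins stay out of the reaction and C6 is untouched.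

Step 9
Reactants: 15 (5R)-3-(bromomethyl)-5-[(1E,5E)-2-{[(tert-butyldiphenylsilyl)oxy]methyl}-6-{[(triethylsilyl)oxy]methyl}-8-[(triethylsilyl)oxy]octa-1,5-dien-1-yl]furan-2(5H)-one
Product: 16 (5R)-3-(bromomethyl)-5-[(1E,5E)-2-{[(tert-butyldiphenylsilyl)oxy]methyl}-8-hydroxy-6-(hydroxymethyl)octa-1,5-dien-1-yl]furan-2(5H)-one
Conditions: AcOH/THF/H2O (3:1:1), rt
Reagents that add atoms: none
Why: primary triethylsilyl ethers are hydrolysed by aqueous acetic acid while the tert-butyldiphenylsilyl ether, the butenolide and the allylic bromide should survive (no amine or fluoride base is used because it would attack the bromide or the acidic C6–H).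

Step 10
Reactants: 16 (5R)-3-(bromomethyl)-5-[(1E,5E)-2-{[(tert-butyldiphenylsilyl)oxy]methyl}-8-hydroxy-6-(hydroxymethyl)octa-1,5-dien-1-yl]furan-2(5H)-one
Product: 17 (2E,6E)-7-[(2R)-4-(bromomethyl)-5-oxo-2,5-dihydrofuran-2-yl]-6-{[(tert-butyldiphenylsilyl)oxy]methyl}-2-(2-oxoethyl)hepta-2,6-dienal
Conditions: Dess–Martin periodinane, NaHCO3, CH2Cl2, 0 °C to rt; used crude at once
Reagents that add atoms: none
Why: Dess–Martin oxidation converts both primary alcohols into aldehydes under buffered non-basic conditions; the resulting 2-alkylidene-1,4-dialdehyde array is the one present in the isolable natural dialdehyde polygodial, and immediate use limits enolisation at C9.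

Step 11
Reactants: 17 (2E,6E)-7-[(2R)-4-(bromomethyl)-5-oxo-2,5-dihydrofuran-2-yl]-6-{[(tert-butyldiphenylsilyl)oxy]methyl}-2-(2-oxoethyl)hepta-2,6-dienal
Product: 19 (1(10)E,4E,6R,7R,8S)-15-[(tert-butyldiphenylsilyl)oxy]-8-hydroxy-14-oxogermacra-1(10),4,11(13)-trien-12,6-olide (8α-alcohol), via allylchromium dichloride 18 (not isolated)
Conditions: CrCl2 (8 equiv), THF, rt, syringe-pump addition to 2 mM; aqueous work-up
Reagents that add atoms: chromium dichloride, Cl[Cr]Cl (its atoms stay only in intermediate 18)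
Why: CrCl2 reduces the allylic bromide to the allylchromium dichloride 18 (Nozaki–Hiyama reaction), which adds through its γ-carbon C7 to the C8 aldehyde with allylic transposition, so that one bond formation closes the ring, moves the double bond to C11=C13 and creates C7 and C8. The closest known reactions are the chromium-mediated macrocyclisations that close germacranolide rings and the Barbier additions of 3-(bromomethyl)butenolides to aldehydes. The ten-membered carbocycle is closed by a 10-exo-trig carbonyl addition, the lactone ring being already present. C7 is set by attack on the butenolide face anti to the C5 alkenyl substituent at C6 (trans-fused lactone, 7R), and C8 by a chair Zimmerman–Traxler transition state in which chromium bridges C13 and the aldehyde oxygen, C9 is pseudo-equatorial and the allyl unit is E-locked by the ring, which should give the anti adduct (8S, 8α-OH). The step needs chemoselectivity between the two aldehydes and against oligomerisation: addition to the C14 enal would place the (E)-C1=C10 olefin in a nine-membered ring and is geometrically excluded, the ring-cis olefins C4=C5 and C1=C10 pre-fold the chain, and high dilution suppresses intermolecular coupling.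

Step 12
Reactants: 19 (1(10)E,4E,6R,7R,8S)-15-[(tert-butyldiphenylsilyl)oxy]-8-hydroxy-14-oxogermacra-1(10),4,11(13)-trien-12,6-olide; 20 (2S)-2-methylbutanoic acid
Product: 21 (1(10)E,4E,6R,7R,8R)-15-[(tert-butyldiphenylsilyl)oxy]-8-{[(2S)-2-methylbutanoyl]oxy}-14-oxogermacra-1(10),4,11(13)-trien-12,6-olide
Conditions: PPh3, DIAD, toluene, 0 °C to rt
Reagents that add atoms: none
Why: Mitsunobu esterification displaces the C8 oxyphosphonium by the carboxylate in an SN2 reaction with inversion (8S to 8R), so the stereochemical correction and the acylation are one operation, and the stereocentre of the acid is not involved.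

Step 13
Reactants: 21 (1(10)E,4E,6R,7R,8R)-15-[(tert-butyldiphenylsilyl)oxy]-8-{[(2S)-2-methylbutanoyl]oxy}-14-oxogermacra-1(10),4,11(13)-trien-12,6-olide
Product: 22 (1(10)E,4E,6R,7R,8R)-15-hydroxy-8-{[(2S)-2-methylbutanoyl]oxy}-14-oxogermacra-1(10),4,11(13)-trien-12,6-olide (CNP0168859.6)
Conditions: HF·pyridine, THF, 0 °C to rt
Reagents that add atoms: none
Why: buffered HF·pyridine cleaves the primary allylic tert-butyldiphenylsilyl ether without strong base, so the enal, the α-methylene lactone and the 8-acyloxy group (prone to E1cB loss under base) should survive.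

Compound list
1 | diethyl (2-oxooxolan-3-yl)phosphonate | CCOP(=O)(OCC)C1CCOC1=O | starting material
2 | acrolein (prop-2-enal) | C=CC=O | starting material
3 | (3E)-3-(prop-2-en-1-ylidene)oxolan-2-one | C=C/C=C1\CCOC1=O | intermediate
4 | (2E)-2-(2-hydroxyethyl)penta-2,4-dien-1-ol | C=C/C=C(/CO)CCO | intermediate
5 | triethyl{[(2E)-2-{2-[(triethylsilyl)oxy]ethyl}penta-2,4-dien-1-yl]oxy}silane | C=C/C=C(/CO[Si](CC)(CC)CC)CCO[Si](CC)(CC)CC | intermediate
6 | (2E)-but-2-enal (crotonaldehyde) | C/C=C/C=O | starting material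
7 | tert-butyldiphenyl(prop-2-yn-1-yloxy)silane | C#CCO[Si](c1ccccc1)(c1ccccc1)C(C)(C)C | starting material
8 | (4S,5E)-1-[(tert-butyldiphenylsilyl)oxy]hept-5-en-2-yn-4-ol | O[C@@H](/C=C/C)C#CCO[Si](c1ccccc1)(c1ccccc1)C(C)(C)C | intermediate
9 | sodium vinylalanate from 8: cyclic alkoxy(alkenyl)bis(2-methoxyethoxy)aluminate in which aluminium bridges the C4 oxygen and C2 of the heptenyne chain (formed in the flask) | [Na+].COCCO[Al-]1(OCCOC)O[C@@H](/C=C/C)C=C1CO[Si](c1ccccc1)(c1ccccc1)C(C)(C)C | intermediate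
10 | (2Z,4S,5E)-1-[(tert-butyldiphenylsilyl)oxy]-2-iodohepta-2,5-dien-4-ol | O[C@@H](/C=C/C)/C=C(/CO[Si](c1ccccc1)(c1ccccc1)C(C)(C)C)I | intermediate
11 | 9-[(3E)-4-{[(triethylsilyl)oxy]methyl}-6-[(triethylsilyl)oxy]hex-3-en-1-yl]-9-borabicyclo[3.3.1]nonane (formed in the flask) | B1(CC/C=C(/CO[Si](CC)(CC)CC)CCO[Si](CC)(CC)CC)C2CCCC1CCC2 | intermediate
12 | (2E,4S,5E,9E)-6-{[(tert-butyldiphenylsilyl)oxy]methyl}-10-{[(triethylsilyl)oxy]methyl}-12-[(triethylsilyl)oxy]dodeca-2,5,9-trien-4-ol | O[C@@H](/C=C/C)/C=C(/CO[Si](c1ccccc1)(c1ccccc1)C(C)(C)C)CC/C=C(/CO[Si](CC)(CC)CC)CCO[Si](CC)(CC)CC | intermediate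
13 | 2-(bromomethyl)prop-2-enoic acid | C=C(CBr)C(=O)O | starting material
14 | (2E,4S,5E,9E)-6-{[(tert-butyldiphenylsilyl)oxy]methyl}-10-{[(triethylsilyl)oxy]methyl}-12-[(triethylsilyl)oxy]dodeca-2,5,9-trien-4-yl 2-(bromomethyl)prop-2-enoate | C=C(CBr)C(=O)O[C@@H](/C=C/C)/C=C(/CO[Si](c1ccccc1)(c1ccccc1)C(C)(C)C)CC/C=C(/CO[Si](CC)(CC)CC)CCO[Si](CC)(CC)CC | intermediate
15 | (5R)-3-(bromomethyl)-5-[(1E,5E)-2-{[(tert-butyldiphenylsilyl)oxy]methyl}-6-{[(triethylsilyl)oxy]methyl}-8-[(triethylsilyl)oxy]octa-1,5-dien-1-yl]furan-2(5H)-one | BrCC1=C[C@@H](/C=C(/CO[Si](c2ccccc2)(c2ccccc2)C(C)(C)C)CC/C=C(/CO[Si](CC)(CC)CC)CCO[Si](CC)(CC)CC)OC1=O | intermediate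
16 | (5R)-3-(bromomethyl)-5-[(1E,5E)-2-{[(tert-butyldiphenylsilyl)oxy]methyl}-8-hydroxy-6-(hydroxymethyl)octa-1,5-dien-1-yl]furan-2(5H)-one | BrCC1=C[C@@H](/C=C(/CO[Si](c2ccccc2)(c2ccccc2)C(C)(C)C)CC/C=C(/CO)CCO)OC1=O | intermediate
17 | (2E,6E)-7-[(2R)-4-(bromomethyl)-5-oxo-2,5-dihydrofuran-2-yl]-6-{[(tert-butyldiphenylsilyl)oxy]methyl}-2-(2-oxoethyl)hepta-2,6-dienal | BrCC1=C[C@@H](/C=C(/CO[Si](c2ccccc2)(c2ccccc2)C(C)(C)C)CC/C=C(/C=O)CC=O)OC1=O | intermediate
18 | allylchromium dichloride from 17 (C13–CrCl2 in place of C13–Br; formed in the flask) | Cl[Cr](Cl)CC1=C[C@@H](/C=C(/CO[Si](c2ccccc2)(c2ccccc2)C(C)(C)C)CC/C=C(/C=O)CC=O)OC1=O | intermediate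
19 | (1(10)E,4E,6R,7R,8S)-15-[(tert-butyldiphenylsilyl)oxy]-8-hydroxy-14-oxogermacra-1(10),4,11(13)-trien-12,6-olide (8α-alcohol, trans-fused lactone, both ring olefins cis within the ring) | C=C1C(=O)O[C@@H]2/C=C(/CO[Si](c3ccccc3)(c3ccccc3)C(C)(C)C)CC/C=C(/C=O)C[C@H](O)[C@@H]12 | intermediate
20 | (2S)-2-methylbutanoic acid | CC[C@H](C)C(O)=O | starting material
21 | (1(10)E,4E,6R,7R,8R)-15-[(tert-butyldiphenylsilyl)oxy]-8-{[(2S)-2-methylbutanoyl]oxy}-14-oxogermacra-1(10),4,11(13)-trien-12,6-olide | C=C1C(=O)O[C@@H]2/C=C(/CO[Si](c3ccccc3)(c3ccccc3)C(C)(C)C)CC/C=C(/C=O)C[C@@H](OC(=O)[C@@H](C)CC)[C@@H]12 | intermediate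
22 | (1(10)E,4E,6R,7R,8R)-15-hydroxy-8-{[(2S)-2-methylbutanoyl]oxy}-14-oxogermacra-1(10),4,11(13)-trien-12,6-olide (CNP0168859.6) | C=C1C(=O)O[C@@H]2/C=C(/CO)CC/C=C(/C=O)C[C@@H](OC(=O)[C@@H](C)CC)[C@@H]12 | target

Total steps: 13. Longest linear sequence: 11 steps (steps 1–3 and 6–13).

Steps most likely to fail

Step 11. The allylchromium may be lost before ring closure (protonation, or vinylogous elimination with opening of the lactone). The dialdehyde may enolise at C9, chains may couple intermolecularly, or the aldehyde may be attacked from the wrong face. Fallback (sets out from 15, comes back at 19): the allyl donor is made isolable and the ring is closed by allylboration without a reducing metal. Borylation of 15 (B2pin2, Pd2(dba)3, toluene/DMSO, 50 °C) would give the allylboronate F1. AcOH/THF/H2O would then give the diol F2, and Dess–Martin oxidation the dialdehyde F3. At high dilution with Sc(OTf)3 in toluene, F3 should undergo intramolecular allylboration through the same chair transition state and give 19 after aqueous work-up.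

Step 12. Elimination of the activated C8 oxygen toward C9 or C7 (both neighbouring hydrogens are allylic) may outrun substitution at this hindered carbinol, and the phosphine may add to the Michael acceptors. Fallback (sets out from 19, comes back at 21): inversion by sulfonate displacement in place of the redox condensation. ClCH2SO2Cl and pyridine in CH2Cl2 at 0 °C would convert 19 into the chloromethanesulfonate F4. Caesium (S)-2-methylbutanoate (from 20 and Cs2CO3, with 18-crown-6 in toluene at 40 °C) should then displace it with inversion to give 21.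

Step 6. Transmetalation of the alkylborane onto the hindered 2-iodoallyl palladium species may be slow, with protodeboronation or β-hydride elimination taking over under the aqueous base. Fallback (sets out from 5, comes back at 12): base-free Negishi coupling. Hydroboration–oxidation of 5 (9-BBN; then NaOH, H2O2) would give the primary alcohol F5, and I2, PPh3, imidazole the iodide F6. Zinc insertion (Zn, LiCl, THF) would give the alkylzinc iodide F7, which should couple with 10 under Pd(dppf)Cl2 catalysis (THF, 40 °C) to give 12.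

Further compounds
F1 | step 11 | (5R)-3-[(4,4,5,5-tetramethyl-1,3,2-dioxaborolan-2-yl)methyl]-5-[(1E,5E)-2-{[(tert-butyldiphenylsilyl)oxy]methyl}-6-{[(triethylsilyl)oxy]methyl}-8-[(triethylsilyl)oxy]octa-1,5-dien-1-yl]furan-2(5H)-one | CC1(C)OB(CC2=C[C@@H](/C=C(/CO[Si](c3ccccc3)(c3ccccc3)C(C)(C)C)CC/C=C(/CO[Si](CC)(CC)CC)CCO[Si](CC)(CC)CC)OC2=O)OC1(C)C
F2 | step 11 | diol allylboronate (F1 without its two triethylsilyl groups) | CC1(C)OB(CC2=C[C@@H](/C=C(/CO[Si](c3ccccc3)(c3ccccc3)C(C)(C)C)CC/C=C(/CO)CCO)OC2=O)OC1(C)C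
F3 | step 11 | dialdehyde allylboronate (boron analogue of 17) | CC1(C)OB(CC2=C[C@@H](/C=C(/CO[Si](c3ccccc3)(c3ccccc3)C(C)(C)C)CC/C=C(/C=O)CC=O)OC2=O)OC1(C)C
F4 | step 12 | chloromethanesulfonate of 19 (same configuration as 19) | C=C1C(=O)O[C@@H]2/C=C(/CO[Si](c3ccccc3)(c3ccccc3)C(C)(C)C)CC/C=C(/C=O)C[C@H](OS(=O)(=O)CCl)[C@@H]12
F5 | step 6 | (3E)-4-{[(triethylsilyl)oxy]methyl}-6-[(triethylsilyl)oxy]hex-3-en-1-ol | OCC/C=C(/CO[Si](CC)(CC)CC)CCO[Si](CC)(CC)CC
F6 | step 6 | (3E)-1-iodo-4-{[(triethylsilyl)oxy]methyl}-6-[(triethylsilyl)oxy]hex-3-ene | ICC/C=C(/CO[Si](CC)(CC)CC)CCO[Si](CC)(CC)CC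
F7 | step 6 | [(3E)-4-{[(triethylsilyl)oxy]methyl}-6-[(triethylsilyl)oxy]hex-3-en-1-yl]zinc iodide | I[Zn]CC/C=C(/CO[Si](CC)(CC)CC)CCO[Si](CC)(CC)CC
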